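**Plan**
- Retrosynthesis cuts three bonds of the pyranone ring at once: C4a–C4, C4–C3 and O1–C2. This is possible because the carbonyl carbon C4 lies between the A-ring carbon C4a and the C3=C2 unit that bears the 3,4-dimethoxyphenyl ring, with O1 on the neighbouring C8a. C4 can therefore enter as carbon monoxide between an ortho-iodophenol and an arylacetylene.
- The iodophenol is traced back through its C–I bond (ortho-lithiation beside a MOM ether), one O–CH3 bond and one aryl C–O bond (Baeyer–Villiger) to 2-hydroxy-4,6-dimethoxybenzaldehyde. The MOM group serves first as protecting group, then as ortho-director.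
- Forward: the A ring is bought, re-oxygenated (steps 1–3), iodinated (step 4) and unmasked (step 5). The pyranone ring, the only ring made, closes in step 6 while the B ring is attached.
- Stereochemistry: none to set. The target has no stereocentre and no stereogenic double bond, so the "single enantiomer" is the achiral compound itself.

Key step: step 6

Remark: 2-hydroxy-4,6-dimethoxybenzaldehyde, 4-ethynyl-1,2-dimethoxybenzene and carbon monoxide are taken as purchased; flavone numbering (O1, C2, C3, C4, C4a, C5–C8, C8a) is used for the target throughout.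

**Route**

Step 1
Reactants: 1 2-hydroxy-4,6-dimethoxybenzaldehyde
Product: 2 2-(methoxymethoxy)-4,6-dimethoxybenzaldehyde
Conditions: NaH, DMF, 0 °C; then MOMCl, 0 °C → rt
Reagents that add atoms: chloromethyl methyl ether (MOMCl), COCCl
Why: Williamson-type O-alkylation (MOM protection) of the sodium phenoxide, with NaH breaking the hydrogen bond to the aldehyde that makes this hydroxyl sluggish under amine bases.

Step 2
Reactants: 2 2-(methoxymethoxy)-4,6-dimethoxybenzaldehyde
Product: 4 2-(methoxymethoxy)-4,6-dimethoxyphenol, via aryl formate 3 (not isolated)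
Conditions: mCPBA, CH2Cl2, 0 °C → rt; then K2CO3, MeOH, 0 °C → rt
Reagents that add atoms: meta-chloroperoxybenzoic acid (mCPBA), OOC(=O)c1cccc(Cl)c1
Why: Baeyer–Villiger (Dakin-type) oxidation in which the ortho,ortho,para-trioxygenated aryl group migrates in preference to hydrogen to give the aryl formate, which mild methanolysis converts into the phenol while the MOM acetal and methyl ethers are left intact.

Step 3
Reactants: 4 2-(methoxymethoxy)-4,6-dimethoxyphenol
Product: 5 1,2,5-trimethoxy-3-(methoxymethoxy)benzene
Conditions: MeI, K2CO3, DMF, rt
Reagents that add atoms: iodomethane, CI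
Why: Williamson O-methylation of the only free hydroxyl, carried out directly on the oxidation-prone phenol so that the oxygen introduced in step 2 is fixed as the future 8-methoxy group.

Step 4
Reactants: 5 1,2,5-trimethoxy-3-(methoxymethoxy)benzene
Product: 7 2-iodo-1,4,5-trimethoxy-3-(methoxymethoxy)benzene, via aryllithium 6 (not isolated)
Conditions: n-BuLi, TMEDA, THF, 0 °C; then I2, THF, −78 °C → rt
Reagents that add atoms: iodine, II
Why: Directed ortho-metalation in which the chelating OMOM group and the adjacent methoxy group jointly acidify the C–H between them (OMOM is a stronger director than OMe, so this site should be favoured over the C–H between the two methoxy groups), and iodinolysis of the aryllithium places iodine ortho to the masked phenol.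

Step 5
Reactants: 7 2-iodo-1,4,5-trimethoxy-3-(methoxymethoxy)benzene
Product: 8 2-iodo-3,5,6-trimethoxyphenol
Conditions: HCl (1.25 M in MeOH), MeOH, rt → 40 °C
Reagents that add atoms: none
Why: Acid-catalysed methanolysis of the MOM acetal (acetal deprotection) under dilute, mild conditions that should leave the aryl methyl ethers and the aryl iodide untouched.

Step 6
Reactants: 8 2-iodo-3,5,6-trimethoxyphenol; 9 4-ethynyl-1,2-dimethoxybenzene; 10 carbon monoxide
Product: 13 isosinensetin (5,7,8,3',4'-pentamethoxyflavone), via hydroxyaryl ynone 11 (not isolated), via enaminone 12 (not isolated)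
Conditions: PdCl2(dppf) (5 mol %), Et2NH, CO (20 bar), 120 °C
Reagents that add atoms: none
Why: Pd(0), formed in situ from PdCl2(dppf), inserts into the C–I bond of 8, CO insertion gives the aroyl–Pd species, and amine-assisted transfer of the acetylide from 9 followed by reductive elimination makes C4a–C4 and C4–C3 in ynone 11. Diethylamine then adds reversibly to the ynone β-carbon to give enaminone 12, and the ortho-phenol displaces the amine at that same carbon (addition–elimination), forming O1–C2. The closest known reaction type is the Pd-catalysed carbonylative annulation of ortho-iodophenols with terminal arylacetylenes in a secondary amine, a carbonylative Sonogashira coupling followed by oxa-Michael closure. The pyranone ring is the only ring closed; the closure is formally 6-endo-dig on the ynone and no stereocentre is created. Two selectivities are needed: carbonylation has to outrun direct alkynylation (which would end in a benzofuran), and the six-membered closure has to outrun 5-exo-dig closure to an aurone. The electron-rich aryl–Pd bond flanked by OH and OMe should insert CO readily under 20 bar while copper-free conditions slow direct acetylide transfer, and routing the closure through enaminone 12 fixes attack at the β-carbon, which can only give the six-membered ring.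

**Compound list**
1 | 2-hydroxy-4,6-dimethoxybenzaldehyde | COc1cc(O)c(C=O)c(OC)c1 | starting material
2 | 2-(methoxymethoxy)-4,6-dimethoxybenzaldehyde | COCOc1cc(OC)cc(OC)c1C=O | intermediate
3 | 2-(methoxymethoxy)-4,6-dimethoxyphenyl formate | COCOc1cc(OC)cc(OC)c1OC=O | intermediate
4 | 2-(methoxymethoxy)-4,6-dimethoxyphenol | COCOc1cc(OC)cc(OC)c1O | intermediate
5 | 1,2,5-trimethoxy-3-(methoxymethoxy)benzene | COCOc1cc(OC)cc(OC)c1OC | intermediate
6 | [3,4,6-trimethoxy-2-(methoxymethoxy)phenyl]lithium | [Li]c1c(OCOC)c(OC)c(OC)cc1OC | intermediate
7 | 2-iodo-1,4,5-trimethoxy-3-(methoxymethoxy)benzene | COCOc1c(I)c(OC)cc(OC)c1OC | intermediate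
8 | 2-iodo-3,5,6-trimethoxyphenol | Oc1c(I)c(OC)cc(OC)c1OC | intermediate
9 | 4-ethynyl-1,2-dimethoxybenzene | C#Cc1ccc(OC)c(OC)c1 | starting material
10 | carbon monoxide | [C-]#[O+] | starting material
11 | 3-(3,4-dimethoxyphenyl)-1-(2-hydroxy-3,4,6-trimethoxyphenyl)prop-2-yn-1-one | COc1ccc(C#CC(=O)c2c(O)c(OC)c(OC)cc2OC)cc1OC | intermediate
12 | (E)-3-(diethylamino)-3-(3,4-dimethoxyphenyl)-1-(2-hydroxy-3,4,6-trimethoxyphenyl)prop-2-en-1-one | CCN(CC)/C(=C/C(=O)c1c(O)c(OC)c(OC)cc1OC)c1ccc(OC)c(OC)c1 | intermediate
13 | isosinensetin, 2-(3,4-dimethoxyphenyl)-5,7,8-trimethoxy-4H-chromen-4-one | COc1ccc(-c2cc(=O)c3c(OC)cc(OC)c(OC)c3o2)cc1OC | target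

**Step count**
Total steps: 6. Longest linear sequence: 6 steps (1 → 13); compounds 9 and 10 enter in step 6.

**Steps most likely to fail**

Step 6. Oxidative addition into the hindered, electron-rich C–I bond may be slow. The aryl–Pd species may then be alkynylated before CO inserts, and this would close to a benzofuran. Diethylamine may also capture the aroyl–Pd species as an amide, or the alkyne may oligomerise at 120 °C. The fallback gives up the Pd/CO assembly for organolithium acylation and the classical chalcone closure. It sets out from 5 and comes back at 13.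
- Compound 5 is lithiated as in step 4 to 6, which is quenched with N-methoxy-N-methylacetamide (THF, −78 °C → 0 °C) to give 1-[3,4,6-trimethoxy-2-(methoxymethoxy)phenyl]ethan-1-one F1.
- Methanolic HCl should remove the acetal to give 1-(2-hydroxy-3,4,6-trimethoxyphenyl)ethan-1-one F2.
- Claisen–Schmidt condensation with 3,4-dimethoxybenzaldehyde (KOH, EtOH, rt) should give (E)-3-(3,4-dimethoxyphenyl)-1-(2-hydroxy-3,4,6-trimethoxyphenyl)prop-2-en-1-one F3.
- Oxidative cyclisation of this 2'-hydroxychalcone (cat. I2, DMSO, 130 °C) should deliver 13.

Step 4. Metalation may occur in part at the C–H between the two methoxy groups, or remain incomplete, so that iodine ends up at the wrong carbon or is not introduced. The fallback replaces the MOM director by the strongest oxygen-based director and sets out from 5, coming back at 8 (step 5 is then not needed).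
- Methanolic HCl on 5 gives 2,3,5-trimethoxyphenol F4.
- NaH and diethylcarbamoyl chloride in THF give 2,3,5-trimethoxyphenyl N,N-diethylcarbamate F5.
- s-BuLi/TMEDA in THF at −78 °C should metalate only between the carbamate and the methoxy group, giving [2-(diethylcarbamoyloxy)-3,4,6-trimethoxyphenyl]lithium F6.
- Quenching with I2 at −78 °C, before any anionic Fries shift, gives 2-iodo-3,5,6-trimethoxyphenyl N,N-diethylcarbamate F7.
- Hydrolysis with NaOH in aqueous EtOH at reflux and acidification should release 8.

Step 5. Ipso-protonation of the very electron-rich iodoarene under acid may cause loss of iodine (protodeiodination) in competition with acetal cleavage, and the free iodophenol may darken by oxidation on handling. The fallback keeps the MOM group on through the C–C bond formation, so that acid is applied only when no C–I bond remains. It sets out from 7 (with 9 and 10) and comes back at 11.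
- Carbonylative Sonogashira coupling of 7 with 9 under CO (PdCl2(PPh3)2 cat., Et3N, THF, CO 5 bar, 50 °C) should give 3-(3,4-dimethoxyphenyl)-1-[3,4,6-trimethoxy-2-(methoxymethoxy)phenyl]prop-2-yn-1-one F8.
- Methanolic HCl then unmasks the phenol to give 11, here isolated.
- Warming 11 with Et2NH in EtOH closes it through 12 to 13, as in the second half of step 6.

**Further compounds**
F1 | step 6 | 1-[3,4,6-trimethoxy-2-(methoxymethoxy)phenyl]ethan-1-one | CC(=O)c1c(OCOC)c(OC)c(OC)cc1OC
F2 | step 6 | 1-(2-hydroxy-3,4,6-trimethoxyphenyl)ethan-1-one | CC(=O)c1c(O)c(OC)c(OC)cc1OC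
F3 | step 6 | (E)-3-(3,4-dimethoxyphenyl)-1-(2-hydroxy-3,4,6-trimethoxyphenyl)prop-2-en-1-one | COc1ccc(/C=C/C(=O)c2c(O)c(OC)c(OC)cc2OC)cc1OC
F4 | step 4 | 2,3,5-trimethoxyphenol | COc1cc(O)c(OC)c(OC)c1
F5 | step 4 | 2,3,5-trimethoxyphenyl N,N-diethylcarbamate | CCN(CC)C(=O)Oc1cc(OC)cc(OC)c1OC
F6 | step 4 | [2-(diethylcarbamoyloxy)-3,4,6-trimethoxyphenyl]lithium | [Li]c1c(OC(=O)N(CC)CC)c(OC)c(OC)cc1OC
F7 | step 4 | 2-iodo-3,5,6-trimethoxyphenyl N,N-diethylcarbamate | CCN(CC)C(=O)Oc1c(I)c(OC)cc(OC)c1OC
F8 | step 5 | 3-(3,4-dimethoxyphenyl)-1-[3,4,6-trimethoxy-2-(methoxymethoxy)phenyl]prop-2-yn-1-one | COCOc1c(OC)c(OC)cc(OC)c1C(=O)C#Cc1ccc(OC)c(OC)c1
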